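## Retrosynthetic overview

1. Rings A (phloroglucinol ring) and B (4-methoxyphenyl ring) are bought. The only ring made is the dihydrofuran ring C, and it is made last.
2. Ring C comes from a 5-exo-tet opening of an (R)-epoxyprenyl side chain by the neighbouring ortho phenoxide (inversion gives 2S). The epoxide comes from a prenyl group, as in the presumed biosynthesis.
3. The epoxide comes from the symmetric diprenyl arene 7 by a catalyst-controlled, desymmetrising mono-epoxidation. Epoxidation, unmasking of the ortho phenols, ring closure and unmasking of the para phenol are run as one operation.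
4. Ortho rather than para ring closure is enforced by ester lability: the para oxygen is a slow-cleaving pivalate, both ortho oxygens are fast-cleaving acetates.
5. 7 ⇒ diprenyl dihydrochalcone 5 ⇒ acylphloroglucinol 3 (double C-prenylation) ⇒ 1 + 2 (Friedel–Crafts acylation).

Assumption: the single stereocentre in the given SMILES is read as (S) at C-2 of the dihydrobenzofuran, and the route delivers that enantiomer.

## Route

Step 1
Reactants: 1 phloroglucinol (benzene-1,3,5-triol); 2 3-(4-methoxyphenyl)propanoic acid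
Product: 3 3-(4-methoxyphenyl)-1-(2,4,6-trihydroxyphenyl)propan-1-one
Conditions: BF3·OEt2 (as solvent), 80 °C, 3 h; then aq. NaOAc, 60 °C
Reagents that add atoms: none
Why: Friedel–Crafts acylation with the free acid, in which phloroglucinol is far more nucleophilic than the anisole ring and the first acyl group deactivates ring A, so mono-C-acylation stops cleanly and the methyl ether survives; no stereocentre is formed.

Step 2
Reactants: 3 3-(4-methoxyphenyl)-1-(2,4,6-trihydroxyphenyl)propan-1-one; 4 prenyl bromide (1-bromo-3-methylbut-2-ene, 2.1 equiv)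
Product: 5 1-[2,4,6-trihydroxy-3,5-bis(3-methylbut-2-en-1-yl)phenyl]-3-(4-methoxyphenyl)propan-1-one
Conditions: 10% aq. KOH (3 equiv), 0 °C, argon, 2 h; then dilute HCl to pH 5
Reagents that add atoms: none
Why: Double C-alkylation of the ambident phloroglucinolate (the classical route to deoxyhumulone-type diprenyl acylphloroglucinols), where water solvates the oxygens and the soft allylic bromide reacts at the two free ring carbons; no stereocentre is formed.

Step 3
Reactants: 5 1-[2,4,6-trihydroxy-3,5-bis(3-methylbut-2-en-1-yl)phenyl]-3-(4-methoxyphenyl)propan-1-one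
Product: 7 3,5-bis(acetyloxy)-2,6-bis(3-methylbut-2-en-1-yl)-4-[3-(4-methoxyphenyl)propanoyl]phenyl 2,2-dimethylpropanoate, via 4-O-pivaloyl diphenol 6 (not isolated)
Conditions: pivaloyl chloride (1.05 equiv), Et3N (1.1 equiv), CH2Cl2, −40 → 0 °C; then Ac2O (4 equiv), Et3N (4 equiv), 4-(dimethylamino)pyridine (10 mol%), 20 °C
Reagents that add atoms: pivaloyl chloride, CC(C)(C)C(=O)Cl; acetic anhydride, CC(=O)OC(C)=O
Why: Chemoselective O-acylation, in which one equivalent of Et3N ionises only the most acidic hydroxyl (para to the ketone, a vinylogous acid) so that it takes the bulky pivaloyl group, after which nucleophile-catalysed acetylation caps both ortho hydroxyls including the chelated one; this masks the electron-rich ring against oxidation and differentiates the para oxygen from the ortho oxygens, with no stereocentre formed.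

Step 4
Reactants: 7 3,5-bis(acetyloxy)-2,6-bis(3-methylbut-2-en-1-yl)-4-[3-(4-methoxyphenyl)propanoyl]phenyl 2,2-dimethylpropanoate
Product: 11 1-[(2S)-4,6-dihydroxy-2-(2-hydroxypropan-2-yl)-5-(3-methylbut-2-en-1-yl)-2,3-dihydro-1-benzofuran-7-yl]-3-(4-methoxyphenyl)propan-1-one, via (R)-monoepoxide triester 8 (not isolated), via epoxy bis-phenol pivalate 9 (not isolated), via ring-closed pivalate 10 (not isolated)
Conditions: (a) 1,2:4,5-di-O-isopropylidene-β-D-erythro-2,3-hexodiulo-2,6-pyranose (Shi ketone from D-fructose, 30 mol%), Oxone (2KHSO5·KHSO4·K2SO4, 0.7 equiv, slow addition), K2CO3, Bu4NHSO4 (5 mol%), MeCN/dimethoxymethane/aq. Na2B4O7–Na2EDTA buffer, pH 10.5, −5 °C, stopped at about 55% consumption of 7; Na2S2O3 quench, extraction and solvent exchange without purification; (b) K2CO3 (4 equiv), MeOH, argon, 0 → 20 °C, 3 h; (c) 50 °C, 12 h; then NaH2PO4/Na2HPO4 buffer, pH 6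
Reagents that add atoms: potassium peroxymonosulfate (KHSO5, the oxidant in Oxone), [K+].[O-]S(=O)(=O)OO
Why: Shi asymmetric epoxidation (chiral dioxirane, spiro transition state) desymmetrises the two equivalent prenyl groups and with the D-fructose-derived ketone gives the (R)-epoxide; base methanolysis then frees the two ortho phenols first, the phenoxide next to the epoxide opens it at the secondary carbon in a 5-exo-tet SN2 reaction with inversion (R → S) while the para oxygen is still blocked, and warming finally removes the pivalate.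

## Compound list

1 | phloroglucinol (benzene-1,3,5-triol) | Oc1cc(O)cc(O)c1 | starting material
2 | 3-(4-methoxyphenyl)propanoic acid | COc1ccc(CCC(=O)O)cc1 | starting material
3 | 3-(4-methoxyphenyl)-1-(2,4,6-trihydroxyphenyl)propan-1-one | COc1ccc(CCC(=O)c2c(O)cc(O)cc2O)cc1 | intermediate
4 | prenyl bromide (1-bromo-3-methylbut-2-ene) | CC(C)=CCBr | starting material
5 | 1-[2,4,6-trihydroxy-3,5-bis(3-methylbut-2-en-1-yl)phenyl]-3-(4-methoxyphenyl)propan-1-one | COc1ccc(CCC(=O)c2c(O)c(CC=C(C)C)c(O)c(CC=C(C)C)c2O)cc1 | intermediate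
6 | 3,5-dihydroxy-2,6-bis(3-methylbut-2-en-1-yl)-4-[3-(4-methoxyphenyl)propanoyl]phenyl 2,2-dimethylpropanoate (formed in the flask) | COc1ccc(CCC(=O)c2c(O)c(CC=C(C)C)c(OC(=O)C(C)(C)C)c(CC=C(C)C)c2O)cc1 | intermediate
7 | 3,5-bis(acetyloxy)-2,6-bis(3-methylbut-2-en-1-yl)-4-[3-(4-methoxyphenyl)propanoyl]phenyl 2,2-dimethylpropanoate | COc1ccc(CCC(=O)c2c(OC(C)=O)c(CC=C(C)C)c(OC(=O)C(C)(C)C)c(CC=C(C)C)c2OC(C)=O)cc1 | intermediate
8 | 3,5-bis(acetyloxy)-2-{[(2R)-3,3-dimethyloxiran-2-yl]methyl}-6-(3-methylbut-2-en-1-yl)-4-[3-(4-methoxyphenyl)propanoyl]phenyl 2,2-dimethylpropanoate (formed in the flask) | COc1ccc(CCC(=O)c2c(OC(C)=O)c(CC=C(C)C)c(OC(=O)C(C)(C)C)c(C[C@H]3OC3(C)C)c2OC(C)=O)cc1 | intermediate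
9 | 2-{[(2R)-3,3-dimethyloxiran-2-yl]methyl}-3,5-dihydroxy-6-(3-methylbut-2-en-1-yl)-4-[3-(4-methoxyphenyl)propanoyl]phenyl 2,2-dimethylpropanoate (formed in the flask) | COc1ccc(CCC(=O)c2c(O)c(CC=C(C)C)c(OC(=O)C(C)(C)C)c(C[C@H]3OC3(C)C)c2O)cc1 | intermediate
10 | (2S)-6-hydroxy-2-(2-hydroxypropan-2-yl)-7-[3-(4-methoxyphenyl)propanoyl]-5-(3-methylbut-2-en-1-yl)-2,3-dihydro-1-benzofuran-4-yl 2,2-dimethylpropanoate (formed in the flask) | COc1ccc(CCC(=O)c2c(O)c(CC=C(C)C)c(OC(=O)C(C)(C)C)c3c2O[C@H](C(C)(C)O)C3)cc1 | intermediate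
11 | 1-[(2S)-4,6-dihydroxy-2-(2-hydroxypropan-2-yl)-5-(3-methylbut-2-en-1-yl)-2,3-dihydro-1-benzofuran-7-yl]-3-(4-methoxyphenyl)propan-1-one (CNP0150199.1) | COc1ccc(CCC(=O)c2c(O)c(CC=C(C)C)c(O)c3c2O[C@H](C(C)(C)O)C3)cc1 | target

## Step count and risk

Total step count: 4. Longest linear sequence: 4 (1 → 3 → 5 → 7 → 11).

The three steps most likely to fail, in order of risk:

**Step 4.** One operation has to deliver three things: a statistical mono-epoxidation of two equivalent alkenes, survival of the aryl esters at pH 10.5, and the right order of acetate and pivalate cleavage. The ceiling is about 45–50% of mono-epoxide, with unreacted 7 returning as recyclable 5; the bis-epoxide and any 6-endo chromanol are the expected by-products.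

The fallback changes the order of bond formation so that no desymmetrisation is needed. It sets out from 3 and comes back at 11. Compound 3 is C-prenylated once (1.0 equiv of 4, aq. KOH, 0 °C) to the mono-prenyl triol 1-[2,4,6-trihydroxy-3-(3-methylbut-2-en-1-yl)phenyl]-3-(4-methoxyphenyl)propan-1-one F6. The protocol of step 3 turns it into 3,5-bis(acetyloxy)-2-(3-methylbut-2-en-1-yl)-4-[3-(4-methoxyphenyl)propanoyl]phenyl 2,2-dimethylpropanoate F7. With a single alkene the Shi epoxidation can be driven to completion with excess Oxone, giving 3,5-bis(acetyloxy)-2-{[(2R)-3,3-dimethyloxiran-2-yl]methyl}-4-[3-(4-methoxyphenyl)propanoyl]phenyl 2,2-dimethylpropanoate F8. K2CO3 in MeOH then leads by way of the epoxy bis-phenol 2-{[(2R)-3,3-dimethyloxiran-2-yl]methyl}-3,5-dihydroxy-4-[3-(4-methoxyphenyl)propanoyl]phenyl 2,2-dimethylpropanoate F9 and the ring-closed (2S)-6-hydroxy-2-(2-hydroxypropan-2-yl)-7-[3-(4-methoxyphenyl)propanoyl]-2,3-dihydro-1-benzofuran-4-yl 2,2-dimethylpropanoate F10 to the deprenyl compound 1-[(2S)-4,6-dihydroxy-2-(2-hydroxypropan-2-yl)-2,3-dihydro-1-benzofuran-7-yl]-3-(4-methoxyphenyl)propan-1-one F11. F11 has one free ring carbon (C-5, between the two hydroxyls) and is C-prenylated there with 4 (aq. KOH, 0 °C) to give 11.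

**Step 3.** The para hydroxyl of 5 is flanked by two prenyl groups, so the mono-pivaloylation may give ortho or bis-pivalates. That would destroy the ortho/para control of step 4.

The fallback changes which oxygen is differentiated. It sets out from 5 and comes back at 11. TBSCl (2.2 equiv) with imidazole in DMF silylates every hydroxyl except the hydrogen-bonded one. By symmetry this gives a single compound, 1-[2,4-bis(tert-butyldimethylsilyloxy)-6-hydroxy-3,5-bis(3-methylbut-2-en-1-yl)phenyl]-3-(4-methoxyphenyl)propan-1-one F3. Shi epoxidation under the conditions of step 4(a) should favour the less shielded prenyl group next to the free hydroxyl, giving 1-[2,4-bis(tert-butyldimethylsilyloxy)-5-{[(2R)-3,3-dimethyloxiran-2-yl]methyl}-6-hydroxy-3-(3-methylbut-2-en-1-yl)phenyl]-3-(4-methoxyphenyl)propan-1-one F4. F4 is closed by that hydroxyl, the only free one (in the pH 10.5 medium, or completed with DBU in CH2Cl2), to 1-[(2S)-4,6-bis(tert-butyldimethylsilyloxy)-2-(2-hydroxypropan-2-yl)-5-(3-methylbut-2-en-1-yl)-2,3-dihydro-1-benzofuran-7-yl]-3-(4-methoxyphenyl)propan-1-one F5. Epoxide formed at the other prenyl group cannot ring-close and is removed by chromatography. Bu4NF in THF at 0 °C then gives 11. The price is a lower ceiling (roughly one third of the material) and a free phenol exposed to the oxidant.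

**Step 2.** Double C-prenylation of acylphloroglucinols typically gives 30–45%, with mono-prenyl, geminal diprenyl and O-prenyl by-products, and 5 is air-sensitive.

The fallback builds the side chains by sigmatropic rearrangement and metathesis. It sets out from 3 and comes back at 5. Allyl bromide with K2CO3 in refluxing acetone etherifies the two non-chelated hydroxyls to 1-[2-hydroxy-4,6-bis(prop-2-en-1-yloxy)phenyl]-3-(4-methoxyphenyl)propan-1-one F1. Heating in N,N-diethylaniline at 190 °C triggers a double aromatic Claisen rearrangement, with Cope relay where an ortho position is blocked. It can only end at the two free ring carbons, giving 1-[2,4,6-trihydroxy-3,5-di(prop-2-en-1-yl)phenyl]-3-(4-methoxyphenyl)propan-1-one F2. Double cross-metathesis with 2-methylbut-2-ene (second-generation Grubbs catalyst RuCl2(=CHPh)(H2IMes)(PCy3), CH2Cl2, 40 °C) converts both allyl groups into prenyl groups and returns to 5.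

## Further compounds

F1 | step 2 | 1-[2-hydroxy-4,6-bis(prop-2-en-1-yloxy)phenyl]-3-(4-methoxyphenyl)propan-1-one | COc1ccc(CCC(=O)c2c(O)cc(OCC=C)cc2OCC=C)cc1
F2 | step 2 | 1-[2,4,6-trihydroxy-3,5-di(prop-2-en-1-yl)phenyl]-3-(4-methoxyphenyl)propan-1-one | COc1ccc(CCC(=O)c2c(O)c(CC=C)c(O)c(CC=C)c2O)cc1
F3 | step 3 | 1-[2,4-bis(tert-butyldimethylsilyloxy)-6-hydroxy-3,5-bis(3-methylbut-2-en-1-yl)phenyl]-3-(4-methoxyphenyl)propan-1-one | COc1ccc(CCC(=O)c2c(O)c(CC=C(C)C)c(O[Si](C)(C)C(C)(C)C)c(CC=C(C)C)c2O[Si](C)(C)C(C)(C)C)cc1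
F4 | step 3 | 1-[2,4-bis(tert-butyldimethylsilyloxy)-5-{[(2R)-3,3-dimethyloxiran-2-yl]methyl}-6-hydroxy-3-(3-methylbut-2-en-1-yl)phenyl]-3-(4-methoxyphenyl)propan-1-one | COc1ccc(CCC(=O)c2c(O)c(C[C@H]3OC3(C)C)c(O[Si](C)(C)C(C)(C)C)c(CC=C(C)C)c2O[Si](C)(C)C(C)(C)C)cc1
F5 | step 3 | 1-[(2S)-4,6-bis(tert-butyldimethylsilyloxy)-2-(2-hydroxypropan-2-yl)-5-(3-methylbut-2-en-1-yl)-2,3-dihydro-1-benzofuran-7-yl]-3-(4-methoxyphenyl)propan-1-one | COc1ccc(CCC(=O)c2c(O[Si](C)(C)C(C)(C)C)c(CC=C(C)C)c(O[Si](C)(C)C(C)(C)C)c3c2O[C@H](C(C)(C)O)C3)cc1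
F6 | step 4 | 1-[2,4,6-trihydroxy-3-(3-methylbut-2-en-1-yl)phenyl]-3-(4-methoxyphenyl)propan-1-one | COc1ccc(CCC(=O)c2c(O)cc(O)c(CC=C(C)C)c2O)cc1
F7 | step 4 | 3,5-bis(acetyloxy)-2-(3-methylbut-2-en-1-yl)-4-[3-(4-methoxyphenyl)propanoyl]phenyl 2,2-dimethylpropanoate | COc1ccc(CCC(=O)c2c(OC(C)=O)cc(OC(=O)C(C)(C)C)c(CC=C(C)C)c2OC(C)=O)cc1
F8 | step 4 | 3,5-bis(acetyloxy)-2-{[(2R)-3,3-dimethyloxiran-2-yl]methyl}-4-[3-(4-methoxyphenyl)propanoyl]phenyl 2,2-dimethylpropanoate | COc1ccc(CCC(=O)c2c(OC(C)=O)cc(OC(=O)C(C)(C)C)c(C[C@H]3OC3(C)C)c2OC(C)=O)cc1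
F9 | step 4 | 2-{[(2R)-3,3-dimethyloxiran-2-yl]methyl}-3,5-dihydroxy-4-[3-(4-methoxyphenyl)propanoyl]phenyl 2,2-dimethylpropanoate | COc1ccc(CCC(=O)c2c(O)cc(OC(=O)C(C)(C)C)c(C[C@H]3OC3(C)C)c2O)cc1
F10 | step 4 | (2S)-6-hydroxy-2-(2-hydroxypropan-2-yl)-7-[3-(4-methoxyphenyl)propanoyl]-2,3-dihydro-1-benzofuran-4-yl 2,2-dimethylpropanoate | COc1ccc(CCC(=O)c2c(O)cc(OC(=O)C(C)(C)C)c3c2O[C@H](C(C)(C)O)C3)cc1
F11 | step 4 | 1-[(2S)-4,6-dihydroxy-2-(2-hydroxypropan-2-yl)-2,3-dihydro-1-benzofuran-7-yl]-3-(4-methoxyphenyl)propan-1-one | COc1ccc(CCC(=O)c2c(O)cc(O)c3c2O[C@H](C(C)(C)O)C3)cc1
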